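**Retrosynthetic overview**
1. Target 28 ⇐ macrocycle 25 (desilylation, C14 oxidation, acetonide cleavage); the ten-membered carbocycle is closed last by ring-closing metathesis at C1=C10 of triene 24.
2. 24 ⇐ alcohol 21 + (S)-2-methylbutanoic acid 23 (asymmetric hydrogenation of tiglic acid).
3. 21 ⇐ aldehyde 19 + ring-locked γ-alkoxyallylboronate 15 (C8–C9 bond; chiral phosphoric acid sets C8 and C9; the dioxane arrives preformed).
4. 19 ⇐ achiral enal 7 + achiral butenolide allylboronate 11 (C6–C7 bond; chiral phosphoric acid sets C6 and C7; translactonisation gives the trans γ-lactone, the first ring formed).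
5. 7 ⇐ but-2-yne-1,4-diol; 11 ⇐ α-methylene-γ-butyrolactone; 15 ⇐ 2-methylidenepropane-1,3-diol. Ring order: γ-lactone, then ten-membered carbocycle (the dioxane is temporary).

Assumption: the SMILES is read literally, i.e. (6R,7S,8R,9S), (2S) ester, both ring alkenes cis within the ring (CIP 1(10)E,4E); labels C1–C15 are germacranolide positions (C6 lactone carbinol, C7 ring fusion, C8 ester carbinol, C9 free carbinol, C14 aldehyde on C10, C15 hydroxymethyl on C4, C11–C13 methylene lactone); (S)-TRIP = (S)-3,3'-bis(2,4,6-triisopropylphenyl)-1,1'-binaphthyl-2,2'-diyl hydrogen phosphate.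

**Route**

Step 1
Reactants: 1 but-2-yne-1,4-diol
Product: 2 4-{[tert-butyl(diphenyl)silyl]oxy}but-2-yn-1-ol
Conditions: NaH (1.0 equiv), THF, 0→23 °C; TBDPSCl (1.0 equiv)
Reagents that add atoms: tert-butyl(chloro)diphenylsilane, CC(C)(C)[Si](Cl)(c1ccccc1)c1ccccc1
Why: One equivalent of NaH gives the sparingly soluble mono-alkoxide of the symmetric diol, which is silylated once (mono-protection by O-silylation); no stereocentre is involved.

Step 2
Reactants: 2 4-{[tert-butyl(diphenyl)silyl]oxy}but-2-yn-1-ol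
Product: 4 (2Z)-4-{[tert-butyl(diphenyl)silyl]oxy}-3-iodobut-2-en-1-ol, via oxa-alanate 3 (not isolated)
Conditions: NaAlH2(OCH2CH2OMe)2 (1.5 equiv), THF, 0 °C; then I2, −78→0 °C
Reagents that add atoms: iodine, II
Why: Hydroxyl-directed trans-hydroalumination delivers hydride to the proximal alkyne carbon and aluminium to the distal one in a five-membered oxa-alanate, and iodinolysis with retention gives the Z iodoalkene with iodine cis to CH2OH.

Step 3
Reactants: 4 (2Z)-4-{[tert-butyl(diphenyl)silyl]oxy}-3-iodobut-2-en-1-ol; 5 but-3-en-1-ylzinc bromide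
Product: 6 (2E)-3-({[tert-butyl(diphenyl)silyl]oxy}methyl)hepta-2,6-dien-1-ol
Conditions: PdCl2(dppf) (5 mol%), THF, 23→50 °C (3 equiv of 5)
Reagents that add atoms: none
Why: Negishi sp2–sp3 cross-coupling proceeds with retention of alkene geometry, so the butenyl chain ends cis to CH2OH (the future ring-cis C4=C5 bond), the excess organozinc covering the free hydroxyl.

Step 4
Reactants: 6 (2E)-3-({[tert-butyl(diphenyl)silyl]oxy}methyl)hepta-2,6-dien-1-ol
Product: 7 (2E)-3-({[tert-butyl(diphenyl)silyl]oxy}methyl)hepta-2,6-dienal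
Conditions: MnO2 (15 equiv), CH2Cl2, 23 °C
Reagents that add atoms: none
Why: MnO2 allylic oxidation is neutral and heterogeneous, so the trisubstituted enal forms without E/Z isomerisation.

Step 5
Reactants: 8 3-methylideneoxolan-2-one (α-methylene-γ-butyrolactone)
Product: 10 3-(bromomethyl)furan-2(5H)-one, via dibromide 9 (not isolated)
Conditions: Br2, CH2Cl2, 0 °C; then Et3N, 0→23 °C
Reagents that add atoms: bromine, BrBr
Why: Bromine adds to the exocyclic alkene and E2 dehydrobromination of the tertiary bromide towards the ring CH2 gives the conjugated butenolide that keeps the primary allylic bromide (bromination–dehydrobromination).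

Step 6
Reactants: 10 3-(bromomethyl)furan-2(5H)-one
Product: 11 3-[(4,4,5,5-tetramethyl-1,3,2-dioxaborolan-2-yl)methyl]furan-2(5H)-one
Conditions: B2pin2, Pd2(dba)3 (2.5 mol%), PhMe, 50 °C
Reagents that add atoms: bis(pinacolato)diboron, CC1(C)OB(OC1(C)C)B1OC(C)(C)C(C)(C)O1
Why: Miyaura-type allylic borylation through a π-allylpalladium intermediate puts boron on the unhindered CH2 terminus and keeps the conjugated butenolide, so the γ-substituent (ring CH2O) is locked trans to CH2B.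

Step 7
Reactants: 12 2-methylidenepropane-1,3-diol
Product: 13 2,2-dimethyl-5-methylidene-1,3-dioxane
Conditions: Me2C(OMe)2, PPTS (cat.), CH2Cl2, 23 °C
Reagents that add atoms: 2,2-dimethoxypropane, COC(C)(C)OC
Why: Acid-catalysed transketalisation of the 1,3-diol gives the six-membered acetonide.

Step 8
Reactants: 13 2,2-dimethyl-5-methylidene-1,3-dioxane
Product: 15 2,2-dimethyl-5-[(4,4,5,5-tetramethyl-1,3,2-dioxaborolan-2-yl)methyl]-4H-1,3-dioxine, via allyllithium 14 (not isolated)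
Conditions: s-BuLi, TMEDA, THF, −78 °C; then i-PrOBpin, −78→0 °C; pH 7 buffer
Reagents that add atoms: 2-isopropoxy-4,4,5,5-tetramethyl-1,3,2-dioxaborolane, CC(C)OB1OC(C)(C)C(C)(C)O1
Why: Allylic deprotonation alpha to oxygen (as for allyl ethers) gives a ring-locked 1-oxyallyl anion that is borylated at the exocyclic CH2 terminus, so the γ-alkoxyallylboronate necessarily has oxygen trans to CH2B (lithiation–borylation).

Step 9
Reactants: 7 (2E)-3-({[tert-butyl(diphenyl)silyl]oxy}methyl)hepta-2,6-dienal; 11 3-[(4,4,5,5-tetramethyl-1,3,2-dioxaborolan-2-yl)methyl]furan-2(5H)-one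
Product: 18 (4R,5R)-5-[(1E)-2-({[tert-butyl(diphenyl)silyl]oxy}methyl)hexa-1,5-dien-1-yl]-4-(hydroxymethyl)-3-methylideneoxolan-2-one, via borate ester 16 (not isolated), via primary-lactone alcohol 17 (not isolated)
Conditions: (S)-TRIP (10 mol%), 4 Å MS, PhMe, −20→0 °C; aq. NaHCO3; then Ti(OiPr)4 (0.2 equiv), CH2Cl2, 23 °C
Reagents that add atoms: none
Why: Proposed new method: chiral phosphoric acid-catalysed allylboration of an enal with a cyclic 2-acyl-allylboronate whose γ-substituent is held trans to CH2B by the butenolide ring, so the closed chair transition state (acid P–OH hydrogen-bonded to a boronate oxygen, P=O to the formyl C–H) can only give the anti adduct, while (S)-TRIP, the antipode of the catalyst that gives Re-face addition to aryl and enal aldehydes, directs Si-face attack and sets C6 as R and thereby C7, after which Ti(OiPr)4-mediated translactonisation from the primary to the secondary allylic oxygen gives the trans γ-lactone; the closest known reactions are phosphoric acid-catalysed allylboration of aldehydes with allyl pinacolboronate and Brønsted acid-accelerated additions of 2-alkoxycarbonyl-allylboronates.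

Step 10
Reactants: 18 (4R,5R)-5-[(1E)-2-({[tert-butyl(diphenyl)silyl]oxy}methyl)hexa-1,5-dien-1-yl]-4-(hydroxymethyl)-3-methylideneoxolan-2-one
Product: 19 (2R,3S)-2-[(1E)-2-({[tert-butyl(diphenyl)silyl]oxy}methyl)hexa-1,5-dien-1-yl]-4-methylidene-5-oxooxolane-3-carbaldehyde
Conditions: Dess–Martin periodinane, CH2Cl2, 0 °C
Reagents that add atoms: none
Why: Dess–Martin oxidation converts the primary alcohol into the aldehyde under neutral, non-epimerising conditions, and the β,γ-unsaturated aldehyde is used at once.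

Step 11
Reactants: 19 (2R,3S)-2-[(1E)-2-({[tert-butyl(diphenyl)silyl]oxy}methyl)hexa-1,5-dien-1-yl]-4-methylidene-5-oxooxolane-3-carbaldehyde; 15 2,2-dimethyl-5-[(4,4,5,5-tetramethyl-1,3,2-dioxaborolan-2-yl)methyl]-4H-1,3-dioxine
Product: 21 (4R,5R)-5-[(1E)-2-({[tert-butyl(diphenyl)silyl]oxy}methyl)hexa-1,5-dien-1-yl]-4-{(R)-[(4S)-2,2-dimethyl-5-methylidene-1,3-dioxan-4-yl](hydroxy)methyl}-3-methylideneoxolan-2-one, via borate ester 20 (not isolated)
Conditions: (S)-TRIP (10 mol%), 4 Å MS, PhMe, −40 °C (1.5 equiv of 15); aq. NaHCO3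
Reagents that add atoms: none
Why: Proposed new method: the same catalyst-controlled allylboration applied to a cyclic γ-alkoxyallylboronate whose enol-ether oxygen is held trans to CH2B by the dioxine ring, so γ-attack through the chair transition state gives only the anti 8,9-diol derivative and unveils the 5-methylidene-1,3-dioxane, with (S)-TRIP directing Si-face attack on the aldehyde to set C8 as R (C9 follows as S) over the weak intrinsic bias of the α-branched aldehyde; the closest known reactions are thermal γ-alkoxyallylboration (anti from E reagents) and phosphoric acid-catalysed crotylboration.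

Step 12
Reactants: 22 (2E)-2-methylbut-2-enoic acid (tiglic acid)
Product: 23 (2S)-2-methylbutanoic acid
Conditions: H2 (4 atm), Ru(OAc)2[(S)-H8-BINAP] (0.5 mol%), MeOH, 20 °C
Reagents that add atoms: none
Why: Carboxylate-directed asymmetric hydrogenation of the α,β-unsaturated acid with the (S)-H8-BINAP ruthenium diacetate complex sets the 2S centre in high ee.

Step 13
Reactants: 21 (4R,5R)-5-[(1E)-2-({[tert-butyl(diphenyl)silyl]oxy}methyl)hexa-1,5-dien-1-yl]-4-{(R)-[(4S)-2,2-dimethyl-5-methylidene-1,3-dioxan-4-yl](hydroxy)methyl}-3-methylideneoxolan-2-one; 23 (2S)-2-methylbutanoic acid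
Product: 24 (R)-[(4S)-2,2-dimethyl-5-methylidene-1,3-dioxan-4-yl]{(2R,3S)-2-[(1E)-2-({[tert-butyl(diphenyl)silyl]oxy}methyl)hexa-1,5-dien-1-yl]-4-methylidene-5-oxooxolan-3-yl}methyl (2S)-2-methylbutanoate
Conditions: DCC, DMAP (0.2 equiv), CH2Cl2, 0→23 °C
Reagents that add atoms: none
Why: Steglich esterification acylates the only free hydroxyl (C8) without touching any stereocentre, which also blocks back-translactonisation.

Step 14
Reactants: 24 (R)-[(4S)-2,2-dimethyl-5-methylidene-1,3-dioxan-4-yl]{(2R,3S)-2-[(1E)-2-({[tert-butyl(diphenyl)silyl]oxy}methyl)hexa-1,5-dien-1-yl]-4-methylidene-5-oxooxolan-3-yl}methyl (2S)-2-methylbutanoate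
Product: 25 (1(10)Z,4E,6R,7S,8R,9S)-15-{[tert-butyl(diphenyl)silyl]oxy}-9,14-(isopropylidenedioxy)-8-[(2S)-2-methylbutanoyloxy]germacra-1(10),4,11(13)-trien-12,6-olide
Conditions: second-generation Hoveyda–Grubbs catalyst RuCl2(H2IMes)(=CH-C6H4-2-O-i-Pr) (15 mol%), PhMe (1 mM), 80 °C
Reagents that add atoms: none
Why: Ring-closing metathesis initiates at the terminal vinyl group and closes onto the 1,1-disubstituted alkene, and the ten-membered ring can only hold the ring-cis trisubstituted alkene, which is the required C1=C10 geometry.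

Step 15
Reactants: 25 (1(10)Z,4E,6R,7S,8R,9S)-15-{[tert-butyl(diphenyl)silyl]oxy}-9,14-(isopropylidenedioxy)-8-[(2S)-2-methylbutanoyloxy]germacra-1(10),4,11(13)-trien-12,6-olide
Product: 26 (1(10)Z,4E,6R,7S,8R,9S)-15-{[tert-butyl(diphenyl)silyl]oxy}-9,14-dihydroxy-8-[(2S)-2-methylbutanoyloxy]germacra-1(10),4,11(13)-trien-12,6-olide
Conditions: AcOH/THF/H2O 3:1:1, 35 °C
Reagents that add atoms: none
Why: Mild aqueous acid hydrolyses the isopropylidene acetal while the TBDPS ether, the ester and the lactone survive and acyl migration is slow.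

Step 16
Reactants: 26 (1(10)Z,4E,6R,7S,8R,9S)-15-{[tert-butyl(diphenyl)silyl]oxy}-9,14-dihydroxy-8-[(2S)-2-methylbutanoyloxy]germacra-1(10),4,11(13)-trien-12,6-olide
Product: 27 (1(10)E,4E,6R,7S,8R,9S)-15-{[tert-butyl(diphenyl)silyl]oxy}-9-hydroxy-8-[(2S)-2-methylbutanoyloxy]-14-oxogermacra-1(10),4,11(13)-trien-12,6-olide
Conditions: TEMPO (15 mol%), PhI(OAc)2 (1.2 equiv), CH2Cl2, 23 °C
Reagents that add atoms: none
Why: TEMPO/PhI(OAc)2 oxidises the primary allylic C14 alcohol chemoselectively beside the secondary C9 alcohol, giving the conjugated enal whose geometry is already fixed by the ring.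

Step 17
Reactants: 27 (1(10)E,4E,6R,7S,8R,9S)-15-{[tert-butyl(diphenyl)silyl]oxy}-9-hydroxy-8-[(2S)-2-methylbutanoyloxy]-14-oxogermacra-1(10),4,11(13)-trien-12,6-olide
Product: 28 (1(10)E,4E,6R,7S,8R,9S)-9,15-dihydroxy-8-[(2S)-2-methylbutanoyloxy]-14-oxogermacra-1(10),4,11(13)-trien-12,6-olide (target)
Conditions: HF·pyridine, THF/pyridine, 0→23 °C
Reagents that add atoms: none
Why: Buffered fluoride desilylation removes the TBDPS ether without acyl migration or conjugate addition to the enal or methylene lactone.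

**Compound list**
1 | but-2-yne-1,4-diol | OCC#CCO | starting material
2 | 4-{[tert-butyl(diphenyl)silyl]oxy}but-2-yn-1-ol | OCC#CCO[Si](c1ccccc1)(c1ccccc1)C(C)(C)C | intermediate
3 | sodium 3-({[tert-butyl(diphenyl)silyl]oxy}methyl)-2,2-bis(2-methoxyethoxy)-2,5-dihydro-1,2-oxaaluminol-2-uide (oxa-alanate) | [Na+].COCCO[Al-]1(OCCOC)OCC=C1CO[Si](c2ccccc2)(c2ccccc2)C(C)(C)C | intermediate
4 | (2Z)-4-{[tert-butyl(diphenyl)silyl]oxy}-3-iodobut-2-en-1-ol | OC/C=C(/CO[Si](c1ccccc1)(c1ccccc1)C(C)(C)C)I | intermediate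
5 | but-3-en-1-ylzinc bromide | C=CCC[Zn]Br | starting material
6 | (2E)-3-({[tert-butyl(diphenyl)silyl]oxy}methyl)hepta-2,6-dien-1-ol | OC/C=C(/CO[Si](c1ccccc1)(c1ccccc1)C(C)(C)C)CCC=C | intermediate
7 | (2E)-3-({[tert-butyl(diphenyl)silyl]oxy}methyl)hepta-2,6-dienal | O=C/C=C(/CO[Si](c1ccccc1)(c1ccccc1)C(C)(C)C)CCC=C | intermediate
8 | 3-methylideneoxolan-2-one | C=C1CCOC1=O | starting material
9 | 3-bromo-3-(bromomethyl)oxolan-2-one (racemic) | BrCC1(Br)CCOC1=O | intermediate
10 | 3-(bromomethyl)furan-2(5H)-one | BrCC1=CCOC1=O | intermediate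
11 | 3-[(4,4,5,5-tetramethyl-1,3,2-dioxaborolan-2-yl)methyl]furan-2(5H)-one | CC1(C)OB(CC2=CCOC2=O)OC1(C)C | intermediate
12 | 2-methylidenepropane-1,3-diol | C=C(CO)CO | starting material
13 | 2,2-dimethyl-5-methylidene-1,3-dioxane | CC1(C)OCC(=C)CO1 | intermediate
14 | (2,2-dimethyl-5-methylidene-1,3-dioxan-4-yl)lithium | [Li]C1OC(C)(C)OCC1=C | intermediate
15 | 2,2-dimethyl-5-[(4,4,5,5-tetramethyl-1,3,2-dioxaborolan-2-yl)methyl]-4H-1,3-dioxine | CC1(C)OCC(CB2OC(C)(C)C(C)(C)O2)=CO1 | intermediate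
16 | (4R)-4-[(1R,2E)-3-({[tert-butyl(diphenyl)silyl]oxy}methyl)-1-[(4,4,5,5-tetramethyl-1,3,2-dioxaborolan-2-yl)oxy]hepta-2,6-dien-1-yl]-3-methylideneoxolan-2-one | C=C1C(=O)OC[C@@H]1[C@H](OB2OC(C)(C)C(C)(C)O2)/C=C(/CO[Si](c2ccccc2)(c2ccccc2)C(C)(C)C)CCC=C | intermediate
17 | (4R)-4-[(1R,2E)-3-({[tert-butyl(diphenyl)silyl]oxy}methyl)-1-hydroxyhepta-2,6-dien-1-yl]-3-methylideneoxolan-2-one | C=C1C(=O)OC[C@@H]1[C@H](O)/C=C(/CO[Si](c2ccccc2)(c2ccccc2)C(C)(C)C)CCC=C | intermediate
18 | (4R,5R)-5-[(1E)-2-({[tert-butyl(diphenyl)silyl]oxy}methyl)hexa-1,5-dien-1-yl]-4-(hydroxymethyl)-3-methylideneoxolan-2-one | C=C1C(=O)O[C@H](/C=C(/CO[Si](c2ccccc2)(c2ccccc2)C(C)(C)C)CCC=C)[C@H]1CO | intermediate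
19 | (2R,3S)-2-[(1E)-2-({[tert-butyl(diphenyl)silyl]oxy}methyl)hexa-1,5-dien-1-yl]-4-methylidene-5-oxooxolane-3-carbaldehyde | C=C1C(=O)O[C@H](/C=C(/CO[Si](c2ccccc2)(c2ccccc2)C(C)(C)C)CCC=C)[C@H]1C=O | intermediate
20 | (4R,5R)-5-[(1E)-2-({[tert-butyl(diphenyl)silyl]oxy}methyl)hexa-1,5-dien-1-yl]-4-{(R)-[(4S)-2,2-dimethyl-5-methylidene-1,3-dioxan-4-yl][(4,4,5,5-tetramethyl-1,3,2-dioxaborolan-2-yl)oxy]methyl}-3-methylideneoxolan-2-one | C=C1C(=O)O[C@H](/C=C(/CO[Si](c2ccccc2)(c2ccccc2)C(C)(C)C)CCC=C)[C@H]1[C@@H](OB2OC(C)(C)C(C)(C)O2)[C@H]3OC(C)(C)OCC3=C | intermediate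
21 | (4R,5R)-5-[(1E)-2-({[tert-butyl(diphenyl)silyl]oxy}methyl)hexa-1,5-dien-1-yl]-4-{(R)-[(4S)-2,2-dimethyl-5-methylidene-1,3-dioxan-4-yl](hydroxy)methyl}-3-methylideneoxolan-2-one | C=C1C(=O)O[C@H](/C=C(/CO[Si](c2ccccc2)(c2ccccc2)C(C)(C)C)CCC=C)[C@H]1[C@@H](O)[C@H]3OC(C)(C)OCC3=C | intermediate
22 | (2E)-2-methylbut-2-enoic acid (tiglic acid) | C/C=C(\C)C(=O)O | starting material
23 | (2S)-2-methylbutanoic acid | CC[C@H](C)C(=O)O | intermediate
24 | (R)-[(4S)-2,2-dimethyl-5-methylidene-1,3-dioxan-4-yl]{(2R,3S)-2-[(1E)-2-({[tert-butyl(diphenyl)silyl]oxy}methyl)hexa-1,5-dien-1-yl]-4-methylidene-5-oxooxolan-3-yl}methyl (2S)-2-methylbutanoate | C=C1C(=O)O[C@H](/C=C(/CO[Si](c2ccccc2)(c2ccccc2)C(C)(C)C)CCC=C)[C@H]1[C@@H](OC(=O)[C@@H](C)CC)[C@H]3OC(C)(C)OCC3=C | intermediate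
25 | (1(10)Z,4E,6R,7S,8R,9S)-15-{[tert-butyl(diphenyl)silyl]oxy}-9,14-(isopropylidenedioxy)-8-[(2S)-2-methylbutanoyloxy]germacra-1(10),4,11(13)-trien-12,6-olide | C=C1C(=O)O[C@@H]2/C=C(/CO[Si](c3ccccc3)(c3ccccc3)C(C)(C)C)CC/C=C4/COC(C)(C)O[C@@H]4[C@H](OC(=O)[C@@H](C)CC)[C@@H]12 | intermediate
26 | (1(10)Z,4E,6R,7S,8R,9S)-15-{[tert-butyl(diphenyl)silyl]oxy}-9,14-dihydroxy-8-[(2S)-2-methylbutanoyloxy]germacra-1(10),4,11(13)-trien-12,6-olide | C=C1C(=O)O[C@@H]2/C=C(/CO[Si](c3ccccc3)(c3ccccc3)C(C)(C)C)CC/C=C(/CO)[C@H](O)[C@H](OC(=O)[C@@H](C)CC)[C@@H]12 | intermediate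
27 | (1(10)E,4E,6R,7S,8R,9S)-15-{[tert-butyl(diphenyl)silyl]oxy}-9-hydroxy-8-[(2S)-2-methylbutanoyloxy]-14-oxogermacra-1(10),4,11(13)-trien-12,6-olide | C=C1C(=O)O[C@@H]2/C=C(/CO[Si](c3ccccc3)(c3ccccc3)C(C)(C)C)CC/C=C(/C=O)[C@H](O)[C@H](OC(=O)[C@@H](C)CC)[C@@H]12 | intermediate
28 | (1(10)E,4E,6R,7S,8R,9S)-9,15-dihydroxy-8-[(2S)-2-methylbutanoyloxy]-14-oxogermacra-1(10),4,11(13)-trien-12,6-olide (CNP0331447.11) | C=C1C(=O)O[C@@H]2/C=C(/CO)CC/C=C(/C=O)[C@H](O)[C@H](OC(=O)[C@@H](C)CC)[C@@H]12 | target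

**Totals and risks**

Total step count: 17. Longest linear sequence: 12 steps (steps 1, 2, 3, 4, 9, 10, 11, 13, 14, 15, 16, 17, from but-2-yne-1,4-diol).

Three steps most likely to fail:

Step 9 (proposed new allylboration). The acyl-substituted allylboronate 11 is a weak nucleophile and may not respond to a phosphoric acid; the sense of induction is assigned by analogy and must be confirmed on the first run. The fallback uses known chromium allylation chemistry; it sets out from enal 7 and bromide 10 and comes back to the route at 17. A catalytic asymmetric Nozaki–Hiyama allylation (CrCl2 10 mol%, a C2-symmetric carbazole bis(oxazoline) ligand, Mn powder, TMSCl, THF) adds the ring-locked allylchromium through the same chair (anti) with ligand-controlled facial selectivity and gives the trimethylsilyl ether F1. Aqueous citric acid in MeOH cleaves it to 17, which is translactonised with Ti(OiPr)4 as in step 9.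

Step 11 (proposed new γ-alkoxyallylboration). The enol acetal 15 is acid-sensitive, aldehyde 19 isomerises easily, and the catalyst may have to override the substrate's own facial bias. The fallback uses a known boron aldol; it sets out from 19 and comes back at 21. Commercial 2,2-dimethyl-1,3-dioxan-5-one is enolised with (c-C6H11)2BCl/Et3N (Et2O, −78 °C) to the ring-locked E-configured dicyclohexylboron enolate F2. This adds to 19 through a Zimmerman–Traxler chair to give the boron aldolate F3, and non-oxidative work-up (MeOH, pH 7 buffer, silica) gives the β-hydroxy ketone F4. The aldol is 8,9-anti, but the facial sense is now substrate-controlled, so the C8 configuration must be verified. Takai–Lombardo methylenation (Zn, CH2Br2, TiCl4, THF, 0 °C) of the ketone then gives 21.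

Step 14 (ring-closing metathesis). The hindered 1,1-disubstituted alkene is held in the dioxane, and oligomerisation or engagement of the methylene lactone may compete. The fallback changes the cyclisation substrate; it sets out from 24 and comes back at 26. The acetonide is removed first (AcOH/THF/H2O, 35 °C) to give the triene diol F5. The ring is then closed on this unconstrained substrate, where the free allylic C9 hydroxyl can assist alkylidene transfer to the hindered alkene (second-generation Hoveyda–Grubbs catalyst, PhMe, 1 mM, 80 °C), giving 26 directly.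

**Further compounds**
F1 | step 9 | (4R)-4-[(1R,2E)-3-({[tert-butyl(diphenyl)silyl]oxy}methyl)-1-[(trimethylsilyl)oxy]hepta-2,6-dien-1-yl]-3-methylideneoxolan-2-one | C=C1C(=O)OC[C@@H]1[C@H](O[Si](C)(C)C)/C=C(/CO[Si](c2ccccc2)(c2ccccc2)C(C)(C)C)CCC=C
F2 | step 11 | 2,2-dimethyl-4H-1,3-dioxin-5-yl dicyclohexylborinate | CC1(C)OCC(OB(C2CCCCC2)C2CCCCC2)=CO1
F3 | step 11 | (R)-[(4R)-2,2-dimethyl-5-oxo-1,3-dioxan-4-yl]{(2R,3R)-2-[(1E)-2-({[tert-butyl(diphenyl)silyl]oxy}methyl)hexa-1,5-dien-1-yl]-4-methylidene-5-oxooxolan-3-yl}methyl dicyclohexylborinate | C=C1C(=O)O[C@H](/C=C(/CO[Si](c2ccccc2)(c2ccccc2)C(C)(C)C)CCC=C)[C@H]1[C@@H](OB(C2CCCCC2)C2CCCCC2)[C@H]3OC(C)(C)OCC3=O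
F4 | step 11 | (4R)-4-[(R)-hydroxy{(2R,3R)-2-[(1E)-2-({[tert-butyl(diphenyl)silyl]oxy}methyl)hexa-1,5-dien-1-yl]-4-methylidene-5-oxooxolan-3-yl}methyl]-2,2-dimethyl-1,3-dioxan-5-one | C=C1C(=O)O[C@H](/C=C(/CO[Si](c2ccccc2)(c2ccccc2)C(C)(C)C)CCC=C)[C@H]1[C@@H](O)[C@H]3OC(C)(C)OCC3=O
F5 | step 14 | (1R,2S)-2-hydroxy-3-(hydroxymethyl)-1-{(2R,3S)-2-[(1E)-2-({[tert-butyl(diphenyl)silyl]oxy}methyl)hexa-1,5-dien-1-yl]-4-methylidene-5-oxooxolan-3-yl}but-3-en-1-yl (2S)-2-methylbutanoate | C=C1C(=O)O[C@H](/C=C(/CO[Si](c2ccccc2)(c2ccccc2)C(C)(C)C)CCC=C)[C@H]1[C@@H](OC(=O)[C@@H](C)CC)[C@@H](O)C(=C)CO
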